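**Plan**
Retrosynthesis: remove the C8 angelate. Open the C6–O–C12 butyrolactone to a 2-methylene-1,4-diol. Take C1–OH back to the ketone. Then cut C2–C3 of the ten-membered carbocycle by a retro-Claisen step that restores an O–C5 bond.
Enabling feature: the ring segment C1(O)–C2H2–C3H(O)–C4(CH3)=C5H (Z) is a γ,δ-unsaturated-ketone retron with an oxygenated allyl terminus. Ring C1–C10 therefore maps onto the eight-membered ring O–C1–C10–C9–C8–C7–C6–C5 of a 2-methyleneoxocane, with C2 as the exocyclic CH2 and C4/C3 as an (E)-alkoxypropenyl group on C5.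
Forward: the chain is joined as C5–C8/C11–C13 (aldol), C9 (MeMgBr), C10/C1 (pyruvate aldol), C3/C4 (alkenylzinc), C2 (methylenation). The rings arise in the order γ-lactone O8–C1 (temporary), eight-membered lactone, ten-membered carbocycle, 1,3-dioxane (temporary), α-methylene-γ-butyrolactone.
Stereochemistry: C6/C7 come from a bought oxazolidinone and C10 from a Cu–bis(oxazoline) catalyst. C8 is relayed from C6–OH and the sacrificial C5 from C6 (Felkin–Anh). C3 and the 4Z geometry come from C5 in the key step, and C1 from C10–OH by chelation.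

Key step: step 16

Remark: germacrane numbering of the target (C1–C15) is used for every intermediate (TBS = tBuMe2Si, TES = Et3Si, PMB = 4-methoxybenzyl, PMP = 4-methoxyphenyl); the acetal carbon of 37–44 and the lactol carbon of 43 are left undefined because both are removed again; all eight starting materials are taken as catalogue compounds.

Step 1
Reactants: 1 1-(tert-butyldimethylsilyloxy)propan-2-one; 2 triethyl phosphonoacetate
Product: 3 ethyl (E)-4-(tert-butyldimethylsilyloxy)-3-methylbut-2-enoate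
Conditions: NaH, THF, 0 °C to rt; minor Z isomer removed on silica
Reagents that add atoms: none
Why: Horner–Wadsworth–Emmons olefination of the methyl ketone should favour the E-enoate (ester trans to the larger CH2OTBS), which puts the CH3 cis to the carbonyl as needed for the later γ-deprotonation.

Step 2
Reactants: 3 ethyl (E)-4-(tert-butyldimethylsilyloxy)-3-methylbut-2-enoate
Product: 4 (E)-4-(tert-butyldimethylsilyloxy)-3-methylbut-2-enoic acid
Conditions: LiOH, THF/MeOH/H2O, rt; cold dilute HCl to pH 4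
Reagents that add atoms: lithium hydroxide [Li+].[OH-]
Why: Plain ester saponification, which should leave the silyl ether and the alkene geometry untouched.

Step 3
Reactants: 4 (E)-4-(tert-butyldimethylsilyloxy)-3-methylbut-2-enoic acid; 5 (R)-4-benzyl-2-oxazolidinone
Product: 7 (R)-4-benzyl-3-[(E)-4-(TBSO)-3-methylbut-2-enoyl]oxazolidin-2-one, via mixed pivalic anhydride 6 (not isolated)
Conditions: PivCl, Et3N, THF, −20 °C; then 5, LiCl, rt
Reagents that add atoms: pivaloyl chloride CC(C)(C)C(=O)Cl (its atoms stay in 6 only)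
Why: Mixed-anhydride N-acylation under LiCl/Et3N needs no strong base, so the enoate geometry should persist; the only stereocentre is bought with 5.

Step 4
Reactants: 7 (R)-4-benzyl-3-[(E)-4-(TBSO)-3-methylbut-2-enoyl]oxazolidin-2-one; 8 2-[(4-methoxybenzyl)oxy]acetaldehyde
Product: 9 (4R)-4-benzyl-3-[(2R,3R)-3-hydroxy-4-(PMBO)-2-(3-TBSO-prop-1-en-2-yl)butanoyl]oxazolidin-2-one (C8 imide; C7 branch; C6–OH; C5–OPMB)
Conditions: Bu2BOTf, Et3N, CH2Cl2, −78 to 0 °C; 8, −78 to 0 °C; pH 7 buffer, H2O2, MeOH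
Reagents that add atoms: none
Why: Deconjugative Evans syn-aldol reaction, in which soft enolisation removes a proton of the cis CH3, and the (Z)-boron dienolate reacts at its α-carbon (C7) through a Zimmerman–Traxler chair on the face away from the benzyl group; this sets C6 and C7 (6,7-syn) and releases the C11=C13 methylene.

Step 5
Reactants: 9 Evans syn-aldol adduct
Product: 10 (2R,3R)-3-hydroxy-N-methoxy-N-methyl-4-(PMBO)-2-(3-TBSO-prop-1-en-2-yl)butanamide
Conditions: MeONHMe·HCl, Me3Al, THF/CH2Cl2, −20 to 0 °C; Rochelle salt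
Reagents that add atoms: N,O-dimethylhydroxylamine hydrochloride CNOC.Cl
Why: Aluminium-amide transamidation (Weinreb amide synthesis) is assisted by the free β-hydroxyl and should release the auxiliary without touching C7.

Step 6
Reactants: 10 Weinreb amide
Product: 11 (3R,4R)-4-hydroxy-5-(PMBO)-3-(3-TBSO-prop-1-en-2-yl)pentan-2-one (C8 methyl ketone; CH3 = C9)
Conditions: MeMgBr (3.5 equiv), THF, −20 to 0 °C; cold aq NH4Cl
Reagents that add atoms: methylmagnesium bromide C[Mg]Br
Why: Weinreb ketone synthesis, whose chelated tetrahedral intermediate prevents over-addition and keeps the doubly activated C7–H safe until the cold quench.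

Step 7
Reactants: 11 β-hydroxy methyl ketone; 12 methyl pyruvate
Product: 15 methyl (2R,5R,6R)-2,6-dihydroxy-2-methyl-4-oxo-7-(PMBO)-5-(3-TBSO-prop-1-en-2-yl)heptanoate, via bis-TMS enol ether 13 (not isolated), via bis-TMS aldol adduct 14 (not isolated)
Conditions: TMSCl, LDA (2.3 equiv), THF, −78 °C, pentane filtration; 12, [Cu((R,R)-t-Bu-box)](OTf)2 (10 mol %), CH2Cl2, −78 °C; 1 N HCl, THF, 0 °C
Reagents that add atoms: chlorotrimethylsilane C[Si](C)(C)Cl (its atoms stay in 13 and 14 only)
Why: Kinetic enolisation at the unhindered CH3 with in situ silylation, then a Cu(II)–bis(oxazoline)-catalysed Mukaiyama aldol addition to the chelated pyruvate, in which the (R,R)-ligand shields one ketone face and should set the C10 tertiary carbinol under catalyst control.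

Step 8
Reactants: 15 dihydroxy keto ester
Product: 17 (3R,5R)-3-hydroxy-3-methyl-5-substituted oxolan-2-one (γ-lactone O8–C1; free C6–OH and C10–OH; all-syn C6/C7/C8), via triol ester 16 (not isolated)
Conditions: Et2BOMe, THF/MeOH 4:1, −78 °C; NaBH4; AcOH quench, MeOH azeotrope; PPTS (cat.), CH2Cl2, rt
Reagents that add atoms: none
Why: Narasaka–Prasad reduction, in which the boron chelate of the less hindered secondary C6 alkoxide and the C8 ketone is attacked axially, anti to the axial C7 branch, to give the 6,8-syn (all-syn) triad; only the new C8–OH is γ to the ester, so lactonisation tells O8 from O6.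

Step 9
Reactants: 17 γ-lactone diol
Product: 18 C6-O-TBS γ-lactone
Conditions: TBSOTf, 2,6-lutidine, CH2Cl2, −78 °C
Reagents that add atoms: tert-butyldimethylsilyl triflate CC(C)(C)[Si](C)(C)OS(=O)(=O)C(F)(F)F
Why: Standard silylation, which at low temperature should take the secondary C6–OH and leave the tertiary C10–OH free.

Step 10
Reactants: 18 C6-O-TBS γ-lactone
Product: 21 C1 carboxylic acid with C8–OTES and free C10–OH, via lithium hydroxy carboxylate 19 (not isolated), via TES ether TES ester 20 (not isolated)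
Conditions: LiOH, THF/H2O, 0 °C, lyophilise; TESCl, imidazole, DMF, 0 °C; K2CO3 (cat.), MeOH/H2O, 0 °C; pH 5.5 buffer
Reagents that add atoms: lithium hydroxide [Li+].[OH-]; chlorotriethylsilane CC[Si](Cl)(CC)CC
Why: Lactone saponification followed by silylation of the salt without acidification stops relactonisation, and mild methanolysis then cleaves only the silyl ester, so O8 is blocked while C1 becomes a free acid.

Step 11
Reactants: 21 C5-O-PMB acid
Product: 22 C5 primary alcohol
Conditions: DDQ, CH2Cl2/pH 7 buffer 10:1, 0 °C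
Reagents that add atoms: none
Why: Oxidative PMB ether cleavage, which should tolerate silyl ethers, the 1,1-disubstituted alkene and the acid.

Step 12
Reactants: 22 C5 primary alcohol
Product: 23 C5 aldehyde (α-OTBS aldehyde acid)
Conditions: Dess–Martin periodinane, NaHCO3, CH2Cl2, 0 °C to rt
Reagents that add atoms: none
Why: Buffered Dess–Martin oxidation should give the α-silyloxy aldehyde without epimerising C6, and the tertiary alcohol is inert.

Step 13
Reactants: 24 4-methoxybenzyl alcohol; 25 trichloroethylene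
Product: 28 1-methoxy-4-[(prop-1-yn-1-yloxy)methyl]benzene, via dichlorovinyl ether 26 (not isolated), via lithium alkoxyacetylide 27 (not isolated)
Conditions: KH, THF, 0 °C; 25, −50 °C to rt; n-BuLi (2.3 equiv), −78 °C; MeI, DMPU, −78 to 0 °C; kept below rt
Reagents that add atoms: iodomethane CI
Why: Standard ynol ether synthesis by alkoxide addition to trichloroethylene, dehydrochlorination with Cl–Li exchange, and C-methylation of the acetylide.

Step 14
Reactants: 23 C5 aldehyde; 28 PMB propynyl ether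
Product: 30 seco acid with (E)-PMBO–C3H=C4(CH3)–C5H(OH) (5,6-anti), via alkenylzirconocene 29 (not isolated)
Conditions: 28, Cp2Zr(H)Cl, CH2Cl2, rt; Me2Zn, toluene, −65 °C; 23 (pre-treated with Me2Zn, 2 equiv), 0 °C; aq NaHCO3/Rochelle salt, Et3N-washed silica
Reagents that add atoms: zirconocene chloride hydride [H][Zr](Cl)(C1C=CC=C1)C1C=CC=C1 (only its H stays in 30)
Why: syn-Hydrozirconation puts Zr on the methyl-bearing carbon β to oxygen and so fixes the E-enol ether, and after Zr-to-Zn transmetalation the alkenylzinc adds to the aldehyde under polar Felkin–Anh control (attack anti to C6–OTBS) to set the sacrificial C5 carbinol 5,6-anti.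

Step 15
Reactants: 30 seco acid
Product: 32 eight-membered lactone (oxocan-2-one O–C1–C10–C9–C8–C7–C6–C5), via mixed nitrobenzoic anhydride 31 (not isolated)
Conditions: MNBA, DMAP, CH2Cl2 (2 mM, syringe pump), rt; Et3N-washed silica
Reagents that add atoms: 2-methyl-6-nitrobenzoic anhydride Cc1cccc([N+](=O)[O-])c1C(=O)OC(=O)c1c(C)cccc1[N+](=O)[O-] (its atoms stay in 31 only)
Why: Shiina macrolactonisation, a basic room-temperature method with precedent for eight-membered lactones, should acylate the secondary C5–OH because O8 is silylated and the tertiary C10–OH is too hindered, with the quaternary C10 and the substituted backbone favouring the folded conformer.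

Step 16
Reactants: 32 eight-membered lactone
Product: 34 ten-membered (4Z)-1-ketone with C3–OPMB, via 2-methyleneoxocane 33 (not isolated)
Conditions: Cp2TiMe2 (4 equiv), toluene, 70 °C, dark; then 110 °C; filtration through basic alumina
Reagents that add atoms: dimethyltitanocene C[Ti](C)(C1C=CC=C1)C1C=CC=C1
Why: Petasis methylenation turns the only carbonyl group (C1) into the exocyclic enol ether 33, whose array C2=C1–O–C5–C4=C3 then undergoes a thermal [3,3]-sigmatropic (Claisen) shift in which C2–C3 forms as C5–O breaks, so that O leaves the ring and C2, C3 and C4 enter it (8 to 10). The closest known reaction type is the methylenation–Claisen ring expansion of vinyl-substituted lactones to cycloalkenones two atoms larger, here speeded by the alkoxy donor on the allyl terminus C3. The ten-membered carbocycle is closed by ring enlargement through a bicyclo[5.3.1]-like transition state in which the five-atom bridge C6–C10 ties C5 to C1, so no end-to-end cyclisation is needed. That short bridge can span the pericyclic array only if C6 sits axial (endo) on C5, which should force the new C4=C5 bond to be Z, while the E-enol ether keeps OPMB equatorial and clear of C6. C3 is the only new stereocentre and is fixed by suprafacial 1,3-chirality transfer from the sacrificial C5 (C2 bonds on the face from which O5 departs), which for the (5S, E) substrate gives 3S whether the array is chair or boat because C2 is unsubstituted. The step needs methylenation of one carbonyl only (secured by holding C12 at the alcohol level and adding the angelate later) and [3,3] rather than ionisation or a [1,3] shift (favoured by neutral, acid-free conditions and by the tether that holds C2 over C3).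

Step 17
Reactants: 34 ten-membered α-hydroxy ketone
Product: 35 C1 alcohol (1,10-anti diol)
Conditions: Zn(BH4)2, Et2O, −30 °C; aq NH4Cl
Reagents that add atoms: none
Why: Chelation-controlled (Cram chelate) reduction, in which the zinc alkoxide of C10–OH binds the C1 carbonyl and hydride comes from the face bearing the small C14 methyl, which is also the peripheral face of the ring, giving the 1,10-anti (and 1,3-anti) alcohol.

Step 18
Reactants: 35 C8-O-TES triol derivative
Product: 36 C1,C8,C10-triol with C3–OPMB and two TBS ethers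
Conditions: PPTS (cat.), MeOH/CH2Cl2, 0 °C
Reagents that add atoms: none
Why: Mild acid methanolysis should remove the secondary TES ether well before the TBS ethers or the PMB ether react.

Step 19
Reactants: 36 triol
Product: 37 C1,C3-O-(4-methoxybenzylidene) acetal with free C8–OH and C10–OH
Conditions: DDQ, 4 Å MS, CH2Cl2, 0 °C
Reagents that add atoms: none
Why: Anhydrous DDQ oxidation of the PMB ether gives an oxocarbenium ion that is trapped by the 1,3-related C1–OH as a six-membered acetal, so the existing PMB group masks both C1–O and C3–O without a new reagent.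

Step 20
Reactants: 37 acetal diol; 38 angelic acid
Product: 40 C8 angelate, via angelic trichlorobenzoic anhydride 39 (not isolated)
Conditions: 38, 2,4,6-trichlorobenzoyl chloride, Et3N, toluene, rt; then 37, 80 °C
Reagents that add atoms: 2,4,6-trichlorobenzoyl chloride O=C(Cl)c1c(Cl)cc(Cl)cc1Cl (its atoms stay in 39 only)
Why: Yamaguchi-type mixed-anhydride esterification without a nucleophilic catalyst is the usual way to keep the Z geometry of angelates, and only the secondary C8–OH can react because C10–OH is tertiary.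

Step 21
Reactants: 40 C8 angelate
Product: 41 C6,C12-diol
Conditions: HF·pyridine, pyridine, THF, 0 °C to rt
Reagents that add atoms: none
Why: Buffered fluoride desilylation should remove both TBS ethers while the ester and the acetal survive.

Step 22
Reactants: 41 C6,C12-diol
Product: 44 α-methylene-γ-butyrolactone acetal, via hydroxy enal 42 (not isolated), via lactol 43 (not isolated)
Conditions: TEMPO (cat.), PhI(OAc)2, CH2Cl2, rt
Reagents that add atoms: none
Why: TEMPO/PhI(OAc)2 oxidative lactonisation of a 1,4-diol takes the primary allylic C12–OH to the enal, C6–OH closes the five-membered lactol (5-exo-trig) and this is oxidised on, the trans fusion being already fixed at C6/C7 and O8 being blocked as the ester.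

Step 23
Reactants: 44 lactone acetal
Product: 45 target CNP0249520.1
Conditions: AcOH/THF/H2O 3:1:1, rt
Reagents that add atoms: none
Why: Mild acid hydrolysis of the strained anti-1,3-diol benzylidene acetal should free C1–OH and C3–OH without harming the angelate, the methylene lactone or any stereocentre.

**Compound list**
1 | 1-(tert-butyldimethylsilyloxy)propan-2-one | CC(=O)CO[Si](C)(C)C(C)(C)C | starting material
2 | triethyl phosphonoacetate | CCOC(=O)CP(=O)(OCC)OCC | starting material
3 | ethyl (E)-4-(TBSO)-3-methylbut-2-enoate | CCOC(=O)/C=C(\C)CO[Si](C)(C)C(C)(C)C | intermediate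
4 | (E)-4-(TBSO)-3-methylbut-2-enoic acid | OC(=O)/C=C(\C)CO[Si](C)(C)C(C)(C)C | intermediate
5 | (R)-4-benzyl-2-oxazolidinone | O=C1N[C@H](Cc2ccccc2)CO1 | starting material
6 | mixed pivalic anhydride of 4 | CC(C)(C)C(=O)OC(=O)/C=C(\C)CO[Si](C)(C)C(C)(C)C | intermediate
7 | (R)-4-benzyl-3-[(E)-4-(TBSO)-3-methylbut-2-enoyl]oxazolidin-2-one | O=C1N(C(=O)/C=C(\C)CO[Si](C)(C)C(C)(C)C)[C@H](Cc2ccccc2)CO1 | intermediate
8 | 2-[(4-methoxybenzyl)oxy]acetaldehyde | O=CCOCc1ccc(OC)cc1 | starting material
9 | Evans syn-aldol adduct (C8 imide, 6,7-syn) | COc1ccc(COC[C@H](O)[C@@H](C(=C)CO[Si](C)(C)C(C)(C)C)C(=O)N2[C@H](Cc3ccccc3)COC2=O)cc1 | intermediate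
10 | C8 Weinreb amide | COc1ccc(COC[C@H](O)[C@@H](C(=C)CO[Si](C)(C)C(C)(C)C)C(=O)N(C)OC)cc1 | intermediate
11 | C8 methyl ketone with free C6–OH | COc1ccc(COC[C@H](O)[C@@H](C(=C)CO[Si](C)(C)C(C)(C)C)C(C)=O)cc1 | intermediate
12 | methyl pyruvate | COC(=O)C(C)=O | starting material
13 | bis-TMS enol ether (C6–OTMS, C8(OTMS)=C9H2) | COc1ccc(COC[C@H](O[Si](C)(C)C)[C@@H](C(=C)CO[Si](C)(C)C(C)(C)C)C(=C)O[Si](C)(C)C)cc1 | intermediate
14 | bis-TMS aldol adduct (C6–OTMS, C10–OTMS) | COc1ccc(COC[C@H](O[Si](C)(C)C)[C@@H](C(=C)CO[Si](C)(C)C(C)(C)C)C(=O)C[C@@](C)(O[Si](C)(C)C)C(=O)OC)cc1 | intermediate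
15 | dihydroxy keto ester (C8 ketone, C10 carbinol R) | COc1ccc(COC[C@H](O)[C@@H](C(=C)CO[Si](C)(C)C(C)(C)C)C(=O)C[C@@](C)(O)C(=O)OC)cc1 | intermediate
16 | triol ester (all-syn C6/C7/C8) | COc1ccc(COC[C@H](O)[C@@H](C(=C)CO[Si](C)(C)C(C)(C)C)[C@H](O)C[C@@](C)(O)C(=O)OC)cc1 | intermediate
17 | γ-lactone O8–C1 with free C6–OH and C10–OH | COc1ccc(COC[C@H](O)[C@@H](C(=C)CO[Si](C)(C)C(C)(C)C)[C@H]2C[C@@](C)(O)C(=O)O2)cc1 | intermediate
18 | C6-O-TBS γ-lactone | COc1ccc(COC[C@H](O[Si](C)(C)C(C)(C)C)[C@@H](C(=C)CO[Si](C)(C)C(C)(C)C)[C@H]2C[C@@](C)(O)C(=O)O2)cc1 | intermediate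
19 | lithium hydroxy carboxylate | COc1ccc(COC[C@H](O[Si](C)(C)C(C)(C)C)[C@@H](C(=C)CO[Si](C)(C)C(C)(C)C)[C@H](O)C[C@@](C)(O)C(=O)[O-])cc1.[Li+] | intermediate
20 | C8-O-TES ether TES ester | COc1ccc(COC[C@H](O[Si](C)(C)C(C)(C)C)[C@@H](C(=C)CO[Si](C)(C)C(C)(C)C)[C@H](O[Si](CC)(CC)CC)C[C@@](C)(O)C(=O)O[Si](CC)(CC)CC)cc1 | intermediate
21 | C1 acid, C8–OTES, C5–OPMB | COc1ccc(COC[C@H](O[Si](C)(C)C(C)(C)C)[C@@H](C(=C)CO[Si](C)(C)C(C)(C)C)[C@H](O[Si](CC)(CC)CC)C[C@@](C)(O)C(=O)O)cc1 | intermediate
22 | C5 primary alcohol acid | OC[C@H](O[Si](C)(C)C(C)(C)C)[C@@H](C(=C)CO[Si](C)(C)C(C)(C)C)[C@H](O[Si](CC)(CC)CC)C[C@@](C)(O)C(=O)O | intermediate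
23 | C5 aldehyde acid | O=C[C@H](O[Si](C)(C)C(C)(C)C)[C@@H](C(=C)CO[Si](C)(C)C(C)(C)C)[C@H](O[Si](CC)(CC)CC)C[C@@](C)(O)C(=O)O | intermediate
24 | 4-methoxybenzyl alcohol | COc1ccc(CO)cc1 | starting material
25 | trichloroethylene | ClC=C(Cl)Cl | starting material
26 | (E)-1,2-dichlorovinyl PMB ether | COc1ccc(CO/C(Cl)=C\Cl)cc1 | intermediate
27 | lithium (PMB-oxy)acetylide | COc1ccc(COC#C[Li])cc1 | intermediate
28 | 1-methoxy-4-[(prop-1-yn-1-yloxy)methyl]benzene | CC#COCc1ccc(OC)cc1 | intermediate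
29 | (E)-[1-(PMBO)prop-1-en-2-yl]zirconocene chloride | COc1ccc(CO/C=C(\C)[Zr](Cl)(C2C=CC=C2)C2C=CC=C2)cc1 | intermediate
30 | seco acid, (E)-enol ether, C5–OH (5,6-anti) | COc1ccc(CO/C=C(\C)[C@H](O)[C@H](O[Si](C)(C)C(C)(C)C)[C@@H](C(=C)CO[Si](C)(C)C(C)(C)C)[C@H](O[Si](CC)(CC)CC)C[C@@](C)(O)C(=O)O)cc1 | intermediate
31 | mixed 2-methyl-6-nitrobenzoic anhydride of 30 | COc1ccc(CO/C=C(\C)[C@H](O)[C@H](O[Si](C)(C)C(C)(C)C)[C@@H](C(=C)CO[Si](C)(C)C(C)(C)C)[C@H](O[Si](CC)(CC)CC)C[C@@](C)(O)C(=O)OC(=O)c2c(C)cccc2[N+](=O)[O-])cc1 | intermediate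
32 | eight-membered lactone (C1–O–C5) | COc1ccc(CO/C=C(\C)[C@H]2[C@H](O[Si](C)(C)C(C)(C)C)[C@@H](C(=C)CO[Si](C)(C)C(C)(C)C)[C@H](O[Si](CC)(CC)CC)C[C@@](C)(O)C(=O)O2)cc1 | intermediate
33 | 2-methyleneoxocane (C1=C2H2) | COc1ccc(CO/C=C(\C)[C@H]2[C@H](O[Si](C)(C)C(C)(C)C)[C@@H](C(=C)CO[Si](C)(C)C(C)(C)C)[C@H](O[Si](CC)(CC)CC)C[C@@](C)(O)C(=C)O2)cc1 | intermediate
34 | ten-membered (4Z)-1-ketone, C3–OPMB | C1[C@H](OCc2ccc(OC)cc2)/C(C)=C\[C@H](O[Si](C)(C)C(C)(C)C)[C@@H](C(=C)CO[Si](C)(C)C(C)(C)C)[C@H](O[Si](CC)(CC)CC)C[C@@](C)(O)C1=O | intermediate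
35 | C1 alcohol (1,10-anti) | C1[C@H](OCc2ccc(OC)cc2)/C(C)=C\[C@H](O[Si](C)(C)C(C)(C)C)[C@@H](C(=C)CO[Si](C)(C)C(C)(C)C)[C@H](O[Si](CC)(CC)CC)C[C@@](C)(O)[C@H]1O | intermediate
36 | C1,C8,C10-triol | C1[C@H](OCc2ccc(OC)cc2)/C(C)=C\[C@H](O[Si](C)(C)C(C)(C)C)[C@@H](C(=C)CO[Si](C)(C)C(C)(C)C)[C@H](O)C[C@@](C)(O)[C@H]1O | intermediate
37 | C1,C3-O-PMP acetal, free C8–OH | C1[C@H](OC2c3ccc(OC)cc3)/C(C)=C\[C@H](O[Si](C)(C)C(C)(C)C)[C@@H](C(=C)CO[Si](C)(C)C(C)(C)C)[C@H](O)C[C@@](C)(O)[C@H]1O2 | intermediate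
38 | angelic acid, (Z)-2-methylbut-2-enoic acid | C/C=C(/C)C(=O)O | starting material
39 | angelic 2,4,6-trichlorobenzoic anhydride | C/C=C(/C)C(=O)OC(=O)c1c(Cl)cc(Cl)cc1Cl | intermediate
40 | C8 angelate | C1[C@H](OC2c3ccc(OC)cc3)/C(C)=C\[C@H](O[Si](C)(C)C(C)(C)C)[C@@H](C(=C)CO[Si](C)(C)C(C)(C)C)[C@H](OC(=O)/C(C)=C\C)C[C@@](C)(O)[C@H]1O2 | intermediate
41 | C6,C12-diol | C1[C@H](OC2c3ccc(OC)cc3)/C(C)=C\[C@H](O)[C@@H](C(=C)CO)[C@H](OC(=O)/C(C)=C\C)C[C@@](C)(O)[C@H]1O2 | intermediate
42 | C12 enal with free C6–OH | C1[C@H](OC2c3ccc(OC)cc3)/C(C)=C\[C@H](O)[C@@H](C(=C)C=O)[C@H](OC(=O)/C(C)=C\C)C[C@@](C)(O)[C@H]1O2 | intermediate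
43 | C6–O–C12 lactol | C1[C@H](OC2c3ccc(OC)cc3)/C(C)=C\[C@@H]4OC(O)C(=C)[C@H]4[C@H](OC(=O)/C(C)=C\C)C[C@@](C)(O)[C@H]1O2 | intermediate
44 | α-methylene-γ-butyrolactone acetal | C1[C@H](OC2c3ccc(OC)cc3)/C(C)=C\[C@@H]4OC(=O)C(=C)[C@H]4[C@H](OC(=O)/C(C)=C\C)C[C@@](C)(O)[C@H]1O2 | intermediate
45 | (1S,3S,4Z,6S,7S,8R,10R)-8-angeloyloxy-1,3,10-trihydroxygermacra-4,11(13)-dien-6,12-olide | C=C1C(=O)O[C@H]2/C=C(/C)[C@@H](O)C[C@H](O)[C@](C)(O)C[C@@H](OC(=O)/C(C)=C\C)[C@H]12 | target

Total step count: 23. Longest linear sequence: 22 (steps 1–12 and 14–23).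

**Steps most likely to fail**

**Step 16.**
- What may go wrong: methylenation of the hindered α-hydroxy lactone may be slow. Alternatively the C5–O bond of the γ-alkoxyallyl ester or ether may ionise before the concerted shift, with ion-pair return, a 1,3-shift and loss of chirality transfer.
- Fallback: it sets out from 18, comes back at 36, and uses the γ-lactone itself as the enol ether source (ketal Claisen rearrangement). It also avoids the alkenylation of a free acid (step 14) and the medium-ring lactonisation (step 15).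
- DDQ in wet CH2Cl2 gives the primary alcohol F1, and Dess–Martin oxidation gives the neutral aldehyde F2.
- The alkenylzinc reagent made from 28 as in step 14 adds to give the allylic alcohol F3.
- Dimethyltitanocene methylenates the only carbonyl group to give the 2-methyleneoxolane F4.
- A trace of PPTS lets C5–OH add to this enol ether to give the bicyclic ketal F5 (2,?-dioxabicyclo[4.2.1]nonane, which contains the same eight-membered ring O5–C1–C10–C9–C8–C7–C6–C5).
- Heating F5 in xylene with catalytic propionic acid opens the C1–O8 arm reversibly to the 2-methyleneoxocane, which is drained by the same [3,3] shift to the hydroxy ketone F6.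
- Zn(BH4)2 then gives 36.

**Step 7.**
- What may go wrong: catalyst control may be eroded by the chiral, Lewis-basic enol silane, or the enol silane may be desilylated before C–C bond formation.
- Fallback: it sets out from 13, comes back at 17, and takes C10 from the chiral pool by self-regeneration of stereocentres.
- NBS converts 13 into the bromomethyl ketone F7.
- The lithium enolate of commercial (2S,5S)-2-tert-butyl-5-methyl-1,3-dioxolan-4-one (from (S)-lactic acid) is alkylated by F7 on the face anti to the tert-butyl group. A citric acid work-up removes the TMS ether and gives the keto dioxolanone F8.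
- Narasaka–Prasad reduction as in step 8 gives the syn diol F9.
- With catalytic PPTS the C8–OH of F9 attacks the dioxolanone carbonyl and gives 17.

**Step 20.**
- What may go wrong: the angelate may isomerise Z to E (tiglate) during a slow acylation of the hindered C8–OH.
- Fallback: it sets out from 37, comes back at 40, and builds the Z-alkene on the ester.
- 37 is esterified with 2-[bis(2,2,2-trifluoroethoxy)phosphoryl]propanoic acid (EDC, DMAP) to give the phosphonopropionate F10.
- A Still–Gennari olefination with acetaldehyde (KHMDS, 18-crown-6, THF, −78 °C) then gives 40.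

**Further compounds**
F1 | step 16 | C5 primary alcohol of the γ-lactone series | OC[C@H](O[Si](C)(C)C(C)(C)C)[C@@H](C(=C)CO[Si](C)(C)C(C)(C)C)[C@H]1C[C@@](C)(O)C(=O)O1
F2 | step 16 | C5 aldehyde of the γ-lactone series | O=C[C@H](O[Si](C)(C)C(C)(C)C)[C@@H](C(=C)CO[Si](C)(C)C(C)(C)C)[C@H]1C[C@@](C)(O)C(=O)O1
F3 | step 16 | C5 allylic alcohol γ-lactone | COc1ccc(CO/C=C(\C)[C@H](O)[C@H](O[Si](C)(C)C(C)(C)C)[C@@H](C(=C)CO[Si](C)(C)C(C)(C)C)[C@H]2C[C@@](C)(O)C(=O)O2)cc1
F4 | step 16 | 2-methyleneoxolane | COc1ccc(CO/C=C(\C)[C@H](O)[C@H](O[Si](C)(C)C(C)(C)C)[C@@H](C(=C)CO[Si](C)(C)C(C)(C)C)[C@H]2C[C@@](C)(O)C(=C)O2)cc1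
F5 | step 16 | bicyclic ketal at C1 (O5 and O8) | COc1ccc(CO/C=C(\C)[C@H]2[C@H](O[Si](C)(C)C(C)(C)C)[C@@H](C(=C)CO[Si](C)(C)C(C)(C)C)[C@H]3C[C@@](C)(O)[C@](C)(O3)O2)cc1
F6 | step 16 | ten-membered (4Z)-1-ketone with free C8–OH | C1[C@H](OCc2ccc(OC)cc2)/C(C)=C\[C@H](O[Si](C)(C)C(C)(C)C)[C@@H](C(=C)CO[Si](C)(C)C(C)(C)C)[C@H](O)C[C@@](C)(O)C1=O
F7 | step 7 | C9 bromomethyl ketone (C6–OTMS) | COc1ccc(COC[C@H](O[Si](C)(C)C)[C@@H](C(=C)CO[Si](C)(C)C(C)(C)C)C(=O)CBr)cc1
F8 | step 7 | C8 keto dioxolanone (C6–OH) | COc1ccc(COC[C@H](O)[C@@H](C(=C)CO[Si](C)(C)C(C)(C)C)C(=O)C[C@@]2(C)O[C@H](C(C)(C)C)OC2=O)cc1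
F9 | step 7 | 6,8-syn diol dioxolanone | COc1ccc(COC[C@H](O)[C@@H](C(=C)CO[Si](C)(C)C(C)(C)C)[C@H](O)C[C@@]2(C)O[C@H](C(C)(C)C)OC2=O)cc1
F10 | step 20 | C8 2-[bis(2,2,2-trifluoroethoxy)phosphoryl]propanoate | C1[C@H](OC2c3ccc(OC)cc3)/C(C)=C\[C@H](O[Si](C)(C)C(C)(C)C)[C@@H](C(=C)CO[Si](C)(C)C(C)(C)C)[C@H](OC(=O)C(C)P(=O)(OCC(F)(F)F)OCC(F)(F)F)C[C@@](C)(O)[C@H]1O2
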